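The route rests on reading ring C (O1, C2, C3, C4, C4a, C8a) as a ring-expanded 2-arylbenzofuran-3(2H)-one: its only CH2, C3, lies between ketone carbon C4 and the aryl-bearing, oxygen-bonded carbon C2, exactly where a one-carbon insertion into the five-membered ring would put it. That carbon is introduced as a cyclopropane across the enol double bond of the silylated benzofuranone. Freeing the cyclopropanolate with fluoride severs the fusion bond: C4 becomes the ketone and C2 is protonated with inversion, so the six-membered ring and the 2S centre arise together. The precursor is an enantioenriched, cis-fused 1a-aryl-6b-silyloxycyclopropa[b]benzofuran with bromine holding the prenyl position.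

Key step: step 5

Remark on the design: the cyclopropanol is masked as a triethylsilyl ether, not a trimethylsilyl ether. The enol ether and the cyclopropyl ether must survive chromatography and the ZnI2 formed during cyclopropanation, and a premature zinc-mediated opening would bypass the stereospecific pathway. The correct hydro prefix of the precursor is 1a,6b-dihydro-1H.

Assumption: the face preferred by the dipeptide-bound zinc carbenoid on this enol ether cannot be predicted with confidence. The ligand enantiomer used in step 4 is the one that gives the configuration drawn.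

Step 1
Reactants: 1 4-bromo-3,5-dimethoxyphenol; 2 (3,4,5-trimethoxyphenyl)acetic acid
Product: 3 1-(3-bromo-6-hydroxy-2,4-dimethoxyphenyl)-2-(3,4,5-trimethoxyphenyl)ethan-1-one
Conditions: BF3·OEt2 (solvent and promoter), 80 °C; then aq. NaOAc
Reagents that add atoms: none
Why: Friedel–Crafts C-acylation, in which the two equivalent free ring positions of 1 are ortho to the hydroxyl and activated by both methoxy groups, and the ortho-hydroxy ketone is held as a difluoroboron chelate that prevents a second acylation.

Step 2
Reactants: 3 1-(3-bromo-6-hydroxy-2,4-dimethoxyphenyl)-2-(3,4,5-trimethoxyphenyl)ethan-1-one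
Product: 4 2-bromo-1-(3-bromo-6-hydroxy-2,4-dimethoxyphenyl)-2-(3,4,5-trimethoxyphenyl)ethan-1-one (racemic)
Conditions: CuBr2 (2.1 equiv), EtOAc/CHCl3 (1:1), reflux
Reagents that add atoms: CuBr2, Br[Cu]Br
Why: Heterogeneous α-bromination of an aryl benzyl ketone through its enol, where CuBr2 delivers bromine to the doubly activated CH2 and leaves the electron-rich rings alone; the new centre is racemic and is erased in step 3.

Step 3
Reactants: 4 2-bromo-1-(3-bromo-6-hydroxy-2,4-dimethoxyphenyl)-2-(3,4,5-trimethoxyphenyl)ethan-1-one
Product: 6 5-bromo-4,6-dimethoxy-3-(triethylsilyloxy)-2-(3,4,5-trimethoxyphenyl)-1-benzofuran, via benzofuranone 5 (not isolated)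
Conditions: i-Pr2NEt (4 equiv), CH2Cl2, 0 → 23 °C, argon; then TESOTf (1.3 equiv), 0 °C
Reagents that add atoms: triethylsilyl trifluoromethanesulfonate (TESOTf), CC[Si](CC)(CC)OS(=O)(=O)C(F)(F)F
Why: Intramolecular Williamson etherification (5-exo-tet SN2 of the phenoxide on the benzylic bromide) closes the furanone, and soft enolisation with O-silylation traps it in the same flask as the aromatic silyl enol ether, so the autoxidation-prone 2-arylbenzofuranone never meets air.

Step 4
Reactants: 6 5-bromo-4,6-dimethoxy-3-(triethylsilyloxy)-2-(3,4,5-trimethoxyphenyl)-1-benzofuran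
Product: 7 (1aR,6bR)-5-bromo-4,6-dimethoxy-6b-(triethylsilyloxy)-1a-(3,4,5-trimethoxyphenyl)-1a,6b-dihydro-1H-cyclopropa[b][1]benzofuran
Conditions: Et2Zn (1.5 equiv), N-Boc-Val-Pro-OMe (1.5 equiv; D,D or L,L enantiomer, chosen for the 1aR,6bR configuration), CH2I2 (3 equiv), CH2Cl2, −40 → 0 °C
Reagents that add atoms: diiodomethane, ICI
Why: Enantioselective Simmons–Smith cyclopropanation of a silyl enol ether, in which the concerted suprafacial methylene transfer makes the ring fusion necessarily cis and the dipeptide-bound carbenoid RZnCH2I selects the alkene face, setting both quaternary centres (1aR, 6bR) in one event; the aryl bromide is inert to the zinc reagent, which is why bromine and not the prenyl alkene is carried here.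

Step 5
Reactants: 7 (1aR,6bR)-5-bromo-4,6-dimethoxy-6b-(triethylsilyloxy)-1a-(3,4,5-trimethoxyphenyl)-1a,6b-dihydro-1H-cyclopropa[b][1]benzofuran
Product: 9 (2S)-6-bromo-5,7-dimethoxy-2-(3,4,5-trimethoxyphenyl)-2,3-dihydro-4H-chromen-4-one, via cyclopropanolate 8 (not isolated)
Conditions: Bu4NF (1.1 equiv), THF/MeOH (4:1), −40 → 0 °C, argon; then AcOH (1.5 equiv), 0 °C
Reagents that add atoms: none
Why: Proposed new method: fluoride attacks silicon and releases cyclopropanolate 8, whose oxygen lone pair pushes into the strained C6b–C1a fusion bond so that C6b becomes the C4 carbonyl while the charge developing at C1a (future C2) is quenched by methanol at the lobe pointing away from the departing carbon, an SE2 protonation with inversion that the dissociating protic medium and the non-coordinating Bu4N+ counter-ion should favour. The closest known reactions are the base-induced opening of 2-arylcyclopropanols, which cleave toward the benzylic carbon with inversion, and the one-carbon homologation of cyclic ketones through silyloxycyclopropanes; neither has been run across the C2–C3 bond of a benzofuran or used to set a flavanone C2 centre. Ring C (O1, C2, C3, C4, C4a, C8a) is not closed by a bond-forming cyclisation: it is the outer perimeter of the 2-oxabicyclo[3.1.0]hexane and appears when the shared bond is cut, so no competing closure mode exists. The new C2 stereocentre is controlled by the 1aR configuration of 7 together with the inversion course, since O1, C3 and the aryl group keep their mutual arrangement and hydrogen enters opposite to C4, which corresponds to 2S. The step needs cleavage of the internal bond and not of the C6b–C1 bond, which the aryl group and the ring oxygen secure by stabilising negative charge at C2 (the alternative is a primary carbanion), helped by the larger strain relief of opening the bicycle. It also needs the product to escape base-induced epimerisation through retro-oxa-Michael ring opening, which the low temperature, the methanol buffer and the acetic acid quench before warming are meant to ensure.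

Step 6
Reactants: 9 (2S)-6-bromo-5,7-dimethoxy-2-(3,4,5-trimethoxyphenyl)-2,3-dihydro-4H-chromen-4-one; 10 prenylboronic acid pinacol ester
Product: 11 (2S)-5,7-dimethoxy-6-(3-methylbut-2-en-1-yl)-2-(3,4,5-trimethoxyphenyl)-2,3-dihydro-4H-chromen-4-one
Conditions: 10 (1.5 equiv), Pd(dppf)Cl2·CH2Cl2 (5 mol %), CsF (3 equiv), THF, 60 °C, argon
Reagents that add atoms: none
Why: Suzuki–Miyaura cross-coupling of an aryl bromide with an allylic pinacol boronate, where the prenyl(aryl)palladium intermediate should reductively eliminate at its unsubstituted terminus to give the linear prenyl group, and the anhydrous fluoride base is mild enough to leave the ketone and the C2 centre alone.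

Step 7
Reactants: 11 (2S)-5,7-dimethoxy-6-(3-methylbut-2-en-1-yl)-2-(3,4,5-trimethoxyphenyl)-2,3-dihydro-4H-chromen-4-one
Product: 12 artoflavanone, (2S)-5-hydroxy-7-methoxy-6-(3-methylbut-2-en-1-yl)-2-(3,4,5-trimethoxyphenyl)-2,3-dihydro-4H-chromen-4-one
Conditions: BCl3 (1.2 equiv), CH2Cl2, −78 → −20 °C; then ice-cold H2O
Reagents that add atoms: none
Why: Chelation-controlled ether cleavage, in which BCl3 bridges the C4 carbonyl and the peri C5 methoxy oxygen so that chloride removes that methyl group alone, the low temperature sparing the four other methyl ethers, the prenyl alkene and the C2 centre.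

Compound list
1 | 4-bromo-3,5-dimethoxyphenol | COc1cc(O)cc(OC)c1Br | starting material
2 | (3,4,5-trimethoxyphenyl)acetic acid | COc1cc(CC(=O)O)cc(OC)c1OC | starting material
3 | 1-(3-bromo-6-hydroxy-2,4-dimethoxyphenyl)-2-(3,4,5-trimethoxyphenyl)ethan-1-one | COc1cc(O)c(C(=O)Cc2cc(OC)c(OC)c(OC)c2)c(OC)c1Br | intermediate
4 | 2-bromo-1-(3-bromo-6-hydroxy-2,4-dimethoxyphenyl)-2-(3,4,5-trimethoxyphenyl)ethan-1-one (racemic) | COc1cc(O)c(C(=O)C(Br)c2cc(OC)c(OC)c(OC)c2)c(OC)c1Br | intermediate
5 | 5-bromo-4,6-dimethoxy-2-(3,4,5-trimethoxyphenyl)-1-benzofuran-3(2H)-one (racemic, not isolated) | COc1cc2OC(c3cc(OC)c(OC)c(OC)c3)C(=O)c2c(OC)c1Br | intermediate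
6 | 5-bromo-4,6-dimethoxy-3-(triethylsilyloxy)-2-(3,4,5-trimethoxyphenyl)-1-benzofuran | COc1cc2oc(-c3cc(OC)c(OC)c(OC)c3)c(O[Si](CC)(CC)CC)c2c(OC)c1Br | intermediate
7 | (1aR,6bR)-5-bromo-4,6-dimethoxy-6b-(triethylsilyloxy)-1a-(3,4,5-trimethoxyphenyl)-1a,6b-dihydro-1H-cyclopropa[b][1]benzofuran (cis-fused; aryl on the carbon bonded to the ring oxygen) | COc1cc2c(c(OC)c1Br)[C@]1(O[Si](CC)(CC)CC)C[C@]1(c1cc(OC)c(OC)c(OC)c1)O2 | intermediate
8 | tetrabutylammonium (1aR,6bR)-5-bromo-4,6-dimethoxy-1a-(3,4,5-trimethoxyphenyl)-1a,6b-dihydro-1H-cyclopropa[b][1]benzofuran-6b-olate (not isolated) | COc1cc2c(c(OC)c1Br)[C@]1([O-])C[C@]1(c1cc(OC)c(OC)c(OC)c1)O2.CCCC[N+](CCCC)(CCCC)CCCC | intermediate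
9 | (2S)-6-bromo-5,7-dimethoxy-2-(3,4,5-trimethoxyphenyl)-2,3-dihydro-4H-chromen-4-one | COc1cc2c(c(OC)c1Br)C(=O)C[C@@H](c1cc(OC)c(OC)c(OC)c1)O2 | intermediate
10 | prenylboronic acid pinacol ester, 4,4,5,5-tetramethyl-2-(3-methylbut-2-en-1-yl)-1,3,2-dioxaborolane | CC(C)=CCB1OC(C)(C)C(C)(C)O1 | starting material
11 | (2S)-5,7-dimethoxy-6-(3-methylbut-2-en-1-yl)-2-(3,4,5-trimethoxyphenyl)-2,3-dihydro-4H-chromen-4-one | COc1cc2c(c(OC)c1CC=C(C)C)C(=O)C[C@@H](c1cc(OC)c(OC)c(OC)c1)O2 | intermediate
12 | artoflavanone, (2S)-5-hydroxy-7-methoxy-6-(3-methylbut-2-en-1-yl)-2-(3,4,5-trimethoxyphenyl)-2,3-dihydro-4H-chromen-4-one | COc1cc2c(c(O)c1CC=C(C)C)C(=O)C[C@@H](c1cc(OC)c(OC)c(OC)c1)O2 | target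

Total step count: 7. Longest linear sequence: 7 steps (from 1 to 12).

Steps most likely to fail

Step 5. The transfer of configuration may be incomplete if protonation occurs from the front side or through a free, planarised carbanion. The peripheral C6b–C1 bond may cleave instead of the fusion bond. The product may also lose its C2 configuration by base-mediated ring opening and reclosure. The fallback uses known chemistry, sets out from 1 and returns at 9. BF3·OEt2-promoted acetylation of 1 with acetic acid should give 1-(3-bromo-6-hydroxy-2,4-dimethoxyphenyl)ethan-1-one F1. Condensation with N,N-dimethylformamide dimethyl acetal should give (2E)-1-(3-bromo-6-hydroxy-2,4-dimethoxyphenyl)-3-(dimethylamino)prop-2-en-1-one F2, which should close under HCl to 6-bromo-5,7-dimethoxy-4H-chromen-4-one F3. Enantioselective conjugate addition of (3,4,5-trimethoxyphenyl)boronic acid, catalysed by Pd(OCOCF3)2 and the t-BuPyOx enantiomer that delivers 2S (NH4PF6, H2O, ClCH2CH2Cl, 60 °C), should then give 9. That cycle stays at divalent palladium, so the aryl bromide should not be touched.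

Step 4. Facial selectivity of the ligand-bound carbenoid may be poor, or methylene transfer sluggish, on this tetrasubstituted and crowded enol ether. The fallback replaces asymmetric induction by physical separation, sets out from 6 and returns at 7. Cyclopropanation with the more electrophilic achiral carbenoid CF3CO2ZnCH2I (Et2Zn, CF3CO2H, CH2I2, CH2Cl2, 0 °C) should give the racemate. Preparative supercritical-fluid chromatography on a polysaccharide chiral stationary phase should separate 7 from (1aS,6bS)-5-bromo-4,6-dimethoxy-6b-(triethylsilyloxy)-1a-(3,4,5-trimethoxyphenyl)-1a,6b-dihydro-1H-cyclopropa[b][1]benzofuran F4. The triethylsilyl ether is what makes this separation practical.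

Step 6. The C2 configuration may erode through retro-oxa-Michael opening and reclosure while the flavanone is heated with fluoride. Oxidative addition at the di-ortho-substituted, electron-rich bromide may be slow. Transmetalation with allylic transposition may deliver the 1,1-dimethylallyl isomer. The fallback is base-free and has no regiochemical ambiguity; it sets out from 9 and returns at 11. Stille coupling with allyltributylstannane (Pd(PPh3)4, toluene, 100 °C) should give (2S)-5,7-dimethoxy-6-(prop-2-en-1-yl)-2-(3,4,5-trimethoxyphenyl)-2,3-dihydro-4H-chromen-4-one F5. Olefin cross-metathesis with 2-methylbut-2-ene and second-generation Grubbs catalyst (CH2Cl2, 40 °C) should then convert the allyl group into the prenyl group of 11.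

Further compounds
F1 | step 5 | 1-(3-bromo-6-hydroxy-2,4-dimethoxyphenyl)ethan-1-one | COc1cc(O)c(C(C)=O)c(OC)c1Br
F2 | step 5 | (2E)-1-(3-bromo-6-hydroxy-2,4-dimethoxyphenyl)-3-(dimethylamino)prop-2-en-1-one | COc1cc(O)c(C(=O)/C=C/N(C)C)c(OC)c1Br
F3 | step 5 | 6-bromo-5,7-dimethoxy-4H-chromen-4-one | COc1cc2occc(=O)c2c(OC)c1Br
F4 | step 4 | (1aS,6bS)-5-bromo-4,6-dimethoxy-6b-(triethylsilyloxy)-1a-(3,4,5-trimethoxyphenyl)-1a,6b-dihydro-1H-cyclopropa[b][1]benzofuran | COc1cc2c(c(OC)c1Br)[C@@]1(O[Si](CC)(CC)CC)C[C@@]1(c1cc(OC)c(OC)c(OC)c1)O2
F5 | step 6 | (2S)-5,7-dimethoxy-6-(prop-2-en-1-yl)-2-(3,4,5-trimethoxyphenyl)-2,3-dihydro-4H-chromen-4-one | COc1cc2c(c(OC)c1CC=C)C(=O)C[C@@H](c1cc(OC)c(OC)c(OC)c1)O2
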